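## Structural features

The target is a 2,4-disubstituted chroman: a benzene ring (ring A, C4a–C8a) fused to a dihydropyran ring (O1, C2, C3, C4). Ring A carries a free hydroxyl at C5, so C4a lies between two oxygen-bearing carbons (C5 and C8a), a 1,2,3-trisubstituted resorcinol pattern. C4 is a doubly benzylic methine that joins C4a to C1 of a 4,5-dimethoxynaphthalene; the naphthalene peri hydrogen and the C5 hydroxyl crowd it from both sides. The two stereocentres, C2 (R, methyl) and C4 (S, naphthyl), are separated by the C3 methylene and are trans on the pyran ring. The fragile parts are the very electron-rich peri-dimethoxynaphthalene (oxidants, strong acids and electrophiles), the free phenol, and the C4–H bond, whose cation both arenes would stabilise. The real difficulty is twofold: placing a bulky carbon substituent on the ring A carbon between the two oxygens, a position that electrophilic substitution of a resorcinol avoids, and relating C4 to C2 across a methylene. The key step answers the first point by building ring A so that C4a is created already bonded to C4. The C4a–C5 unit comes from a 1-siloxyalkyne and C6–C7–C8–C8a from a vinylketene, which places oxygen on both neighbours of C4a automatically.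

## Logic of the disconnections

**24 to 23.** The O1–C2 ether bond is cut. An aryl ether at a secondary carbon is the natural product of an SN2 closure by a phenol oxygen, and opening the pyran leaves an open chain whose stereocentres can be set before any ring exists. In 23 the two ring A hydroxyls flank C4a and are exchanged by rotation about C4–C4a, so either may close and no differentiation is needed. The forward step must invert C2 cleanly, so 23 carries the carbinol centre as S, and it must not ionise C4.

**23 to 22.** Two O–Si bonds are cut. 22 is what the annulation delivers, and because of the symmetry just noted both silyl groups can leave together, which saves a step. The silyl groups must outlast organolithium and photochemical steps and still fall to fluoride.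

**22 to 14 and 17.** Ring A is taken apart at C4a–C8a, C5–C6 and C8–C8a, and at C6–C7 inside the four-carbon partner. Only this cut lets C4a arrive already attached to the C4 methine and flanked by oxygen on both sides. One aromatic ring disappears; what remains is the acyclic alkyne 14 holding both stereocentres and the four-carbon unit 17. The forward step needs complete regiocontrol in the union of ketene and alkyne, neutral conditions that leave C2 and C4 alone, and light that reaches 17 despite the naphthalene chromophore of 14.

**17 to 15.** The C=N2 bond is cut. 15 supplies all four carbons. The forward step must place the diazo group on the methyl carbon of a polymerisable enone, hence diazo transfer to a transiently acylated enolate.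

**14 to 12.** The alkyne carbon next to the future C4 is removed and the O–Si bond is cut; this undoes a one-carbon homologation that forms the C4–C(alkyne) and C≡C bonds. A 1-siloxyalkyne is an ester at a different oxidation level, and 12 is an ordinary α-aryl ester. The forward step must insert the carbon with retention at the migrating centre and must add to the ester carbonyl faster than it removes the acidic α-hydrogen.

**12 to 11 to 8.** The O–CH3 and O–Si bonds are cut and the acyl C–O bond of a five-membered ring is restored. Going back to the cyclic 8 puts both stereocentres on one ring, where their relationship can be controlled. The forward steps must keep the opened chain from reclosing, so both oxygens are capped before the free acid appears.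

**8 to 7 to 4 and 5.** The C3–C4 bond (target numbering) is cut, after the future C4 is allowed to lose its configuration in 7. 5 brings C2 with its oxygen, its methyl and C3 from the chiral pool; 4 brings the naphthylacetic unit. The forward steps need attack only at the CH2 of 5, and the cis arrangement of 8 must be the favoured one at equilibrium.

**4 to 3 to 2 to 1.** The naphthalene C1–CH2 bond and then the C–Br bond are cut. 1 is commercial, and its position para to a methoxy group is the most nucleophilic one. The forward steps need monobromination and a coupling that tolerates a hindered, electron-rich aryl bromide.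

## Other disconnections considered

**Alternative 1:** Oxygen O1 is excised from between C8a and C2. This leads from the lactone A1, (4S)-5-(benzyloxy)-4-(4,5-dimethoxynaphthalen-1-yl)chroman-2-one, back to the indanone A2, (3S)-4-(benzyloxy)-3-(4,5-dimethoxynaphthalen-1-yl)indan-1-one. Forward, a buffered peracid or a Baeyer–Villiger monooxygenase would insert oxygen on the aryl side of the ketone of A2 and form C8a–O1 and O1–C2 in one operation.
- In its favour: ring A is bought and not built. The C4 centre of A2 is β to the carbonyl, so it cannot epimerise by enolisation, and it could be set by catalytic asymmetric conjugate arylation. On configurational security of C4 this alternative is better than the chosen plan, which relies on an equilibration and carries an enolisable centre through several steps. The oxygen insertion is also a simpler event than a four-stage pericyclic cascade, an equal or slightly better point.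
- Against it, structure: A1 has a carbonyl where the target has the C2 methyl stereocentre. Methyl addition, reduction and a stereocontrolled closure would still be needed, plus benzyl removal. Reduction of the derived oxocarbenium ion would be expected to favour the cis isomer, not the trans one required.
- Against it, mechanism: the migrating arene carbon of A2 is meta to the benzyloxy group and gains nothing from it, so competition with CH2 migration stays open. A peracid is also a poor match for a peri-dimethoxynaphthalene, which is oxidised easily; an enzyme would avoid this but would have to accept a very bulky ketone.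
- Step economy: A2 must itself be assembled with its crowded 3,4-pattern, and at least four operations would follow A1. The sequence should be as long as or longer than the chosen one, which needs two steps after ring A is formed.

**Alternative 2:** The pyran ring is cut at C3–C4 and O1–C2, a retro-hetero-Diels–Alder. It leads from the cyclic acetal A3, (2R,4S)-2-ethoxy-4-(4,5-dimethoxynaphthalen-1-yl)chroman-5-ol (cis), to the diarylcarbinol A4, 2-[(4,5-dimethoxynaphthalen-1-yl)(hydroxy)methyl]benzene-1,3-diol. The path runs through the ortho-quinone methide A5, 6-[(4,5-dimethoxynaphthalen-1-yl)methylidene]-5-hydroxycyclohexa-2,4-dien-1-one, and ethoxyethene A6. Forward, a chiral phosphoric acid would dehydrate A4, hold A5 by hydrogen bonds and direct A6 across C4 and oxygen.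
- In its favour: it is convergent, both arenes are bought, and ring closure and C4 come from one catalytic step. In step count it is better than the chosen plan. It is equal to the chosen plan in exploiting the twofold symmetry of the resorcinol ring, since either oxygen of A5 can serve as the heteroatom.
- Against it, structure: A3 has an ethoxy group where methyl must stand. The acetal must be exchanged for methyl through an oxocarbenium ion (for example with AlMe3). Attack anti to the C4 aryl group should favour the trans isomer, but this is a second stereochemical problem to solve.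
- Against it, mechanism: the cation behind A5 is stabilised by a methoxynaphthyl group and two hydroxyls. Ionisation is easy, but so are the uncatalysed background addition, self-condensation of A4 through its own nucleophilic ring, and reversible ring opening of A3 under the Lewis acid needed for the methyl exchange. Each would erode the C4 configuration.
- Comparison: the chosen plan is the better one on stereochemical security, because it never places positive charge on C4 and takes C2 from the chiral pool.

**Alternative 3:** The C2–C3 and O1–C2 bonds are cut. This leads from the lactol A7, (4S)-4-(4,5-dimethoxynaphthalen-1-yl)chromane-2,5-diol (both anomers), to the 1,1-diarylethene A8, 2-[1-(4,5-dimethoxynaphthalen-1-yl)ethenyl]benzene-1,3-diol. Forward, Rh(acac)(CO)2 with a chiral bisphosphite or phosphine–phosphite ligand under CO/H2 would deliver hydrogen to C4 and a formyl group to the terminal carbon of A8. A resorcinol hydroxyl would then capture the aldehyde as A7.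
- In its favour: atom economy, a cheap one-carbon source, and a substrate without protecting groups. C4 and the C2–C3 bond come from one catalytic step and lactol formation is spontaneous. In atom economy and step count it is equal to or better than the chosen plan.
- Against it, mechanism: enantioselective hydroformylation of 1,1-disubstituted alkenes is the least developed of the key steps considered. The catalyst must tell apart two aryl groups of similar size, a 1,1-diarylethene inserts slowly and is prone to hydrogenation, and free phenols can displace phosphite ligands.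
- Against it, structure: as in alternative 2, A7 has oxygen at C2 where methyl belongs. The lactol carbon must still become a methyl-bearing stereocentre of defined configuration, so the endgame is no shorter than the chosen one.
- Comparison: the chosen plan is better in the precedent for its key step and in stereocontrol.

Key step: step 10

Remark: read from its SMILES, the target is (2R,4S), with methyl and naphthyl trans on the pyran ring; the route is planned for this isomer.
Remark: 17 is a low-molecular-weight diazo compound and is made, kept and used only as a cold, dilute solution protected from light.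

## Route

Step 1
Reactants: 1 1,8-dimethoxynaphthalene
Product: 2 1-bromo-4,5-dimethoxynaphthalene
Conditions: NBS (1.0 equiv), MeCN, 0 °C → rt, dark
Reagents that add atoms: N-bromosuccinimide, O=C1CCC(=O)N1Br
Why: Electrophilic aromatic bromination; the position para to a methoxy group is the most nucleophilic site of 1 and the peri positions are occupied, so one equivalent of NBS should give the 4-bromide selectively.

Step 2
Reactants: 2 1-bromo-4,5-dimethoxynaphthalene
Product: 3 tert-butyl 2-(4,5-dimethoxynaphthalen-1-yl)acetate
Conditions: BrZnCH2CO2t-Bu (1.5 equiv), Pd[P(t-Bu)3]2 (3 mol %), THF, rt → 50 °C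
Reagents that add atoms: (2-tert-butoxy-2-oxoethyl)zinc bromide, CC(C)(C)OC(=O)C[Zn]Br
Why: Palladium-catalysed α-arylation of a Reformatsky reagent (Negishi-type coupling); the bulky, electron-rich phosphine lets zerovalent palladium insert into the hindered, electron-rich C–Br bond, and the neutral zinc enolate avoids Claisen condensation.

Step 3
Reactants: 3 tert-butyl 2-(4,5-dimethoxynaphthalen-1-yl)acetate
Product: 4 2-(4,5-dimethoxynaphthalen-1-yl)acetic acid
Conditions: CF3CO2H, CH2Cl2, 0 °C → rt
Reagents that add atoms: none
Why: Acidolysis of a tert-butyl ester by alkyl–oxygen cleavage with loss of isobutene; the free acid is needed because its dianion, unlike an ester enolate, opens epoxides readily.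

Step 4
Reactants: 4 2-(4,5-dimethoxynaphthalen-1-yl)acetic acid; 5 (S)-2-methyloxirane
Product: 7 (5S)-3-(4,5-dimethoxynaphthalen-1-yl)-5-methyloxolan-2-one (both C3 epimers), via hydroxy acid 6 (not isolated)
Conditions: LiN(i-Pr)2 (2.2 equiv), THF, −78 → 0 °C; 5 (1.5 equiv), 0 °C → rt, sealed; aq HCl; TsOH (cat.), PhMe, 60 °C
Reagents that add atoms: none
Why: Alkylation of a carboxylic acid dianion with an epoxide followed by acid-catalysed lactonisation; SN2 attack at the unsubstituted epoxide carbon leaves the C–O stereocentre of 5 untouched, while the new α-centre forms without control and is corrected in step 5.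

Step 5
Reactants: 7 (5S)-3-(4,5-dimethoxynaphthalen-1-yl)-5-methyloxolan-2-one (both C3 epimers)
Product: 8 (3S,5S)-3-(4,5-dimethoxynaphthalen-1-yl)-5-methyloxolan-2-one (cis)
Conditions: DBU (0.3 equiv), PhMe, 40 °C; chromatography, trans epimer re-submitted
Reagents that add atoms: none
Why: Thermodynamic epimerisation through the lactone enolate; in the cis isomer both substituents can sit pseudo-equatorially on the envelope, reprotonation anti to the C5 methyl group leads to the same isomer, and C5 is not touched, so the future C4 is set relative to the chiral-pool centre.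

Step 6
Reactants: 8 (3S,5S)-3-(4,5-dimethoxynaphthalen-1-yl)-5-methyloxolan-2-one
Product: 11 (2S,4S)-4-(tert-butyldimethylsilyloxy)-2-(4,5-dimethoxynaphthalen-1-yl)pentanoic acid, via potassium carboxylate 9 (not isolated), via bis-silyl ester 10 (not isolated)
Conditions: KOH (1.05 equiv), MeOH–H2O, 0 °C → rt, evaporate; TBSCl (2.5 equiv), imidazole, DMF, rt; then AcOH–THF–H2O, rt, short
Reagents that add atoms: potassium hydroxide, [K+].[OH-]; tert-butyldimethylsilyl chloride, CC(C)(C)[Si](C)(C)Cl
Why: Lactone saponification, silylation of hydroxyl and carboxylate, and selective hydrolysis of the far more labile silyl ester; the carboxylate is not enolised under these conditions, and capping the hydroxyl before the acid is set free prevents relactonisation.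

Step 7
Reactants: 11 (2S,4S)-4-(tert-butyldimethylsilyloxy)-2-(4,5-dimethoxynaphthalen-1-yl)pentanoic acid
Product: 12 methyl (2S,4S)-4-(tert-butyldimethylsilyloxy)-2-(4,5-dimethoxynaphthalen-1-yl)pentanoate
Conditions: MeI (1.5 equiv), KHCO3 (2 equiv), DMF, rt
Reagents that add atoms: iodomethane, CI
Why: SN2 O-methylation of the carboxylate; bicarbonate is too weak a base to enolise the α-aryl ester, so the C2 configuration should be kept.

Step 8
Reactants: 12 methyl (2S,4S)-4-(tert-butyldimethylsilyloxy)-2-(4,5-dimethoxynaphthalen-1-yl)pentanoate
Product: 14 (3S,5S)-5-(tert-butyldimethylsilyloxy)-3-(4,5-dimethoxynaphthalen-1-yl)-1-(triisopropylsilyloxy)hex-1-yne, via lithium ynolate 13 (not isolated)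
Conditions: CH2Br2 (2.2 equiv), lithium 2,2,6,6-tetramethylpiperidide (2.2 equiv), THF, −78 °C; 12; n-BuLi (4 equiv), −78 → 0 °C; i-Pr3SiCl, −78 °C → rt; neutral alumina
Reagents that add atoms: dibromomethane, BrCBr; chlorotri(propan-2-yl)silane, CC(C)[Si](Cl)(C(C)C)C(C)C
Why: Kowalski ester homologation halted at the ynolate; LiCHBr2 adds to the ester, bromine–lithium exchange on the resulting dibromo enolate triggers a 1,2-shift of the α-carbon with retention, and the bulky silyl chloride traps 13 on oxygen, the standard entry to 1-(triisopropylsiloxy)alkynes from esters.

Step 9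
Reactants: 15 but-3-en-2-one (methyl vinyl ketone)
Product: 17 1-diazobut-3-en-2-one, via trifluoroacetyl diketone 16 (not isolated)
Conditions: LiN(SiMe3)2 (1.1 equiv), THF, −78 °C, 15 added slowly; CF3CO2CH2CF3 (1.2 equiv); aq HCl; then 4-AcNHC6H4SO2N3, Et3N, H2O (1 equiv), MeCN, rt; kept as a cold solution
Reagents that add atoms: 4-acetamidobenzenesulfonyl azide, CC(=O)Nc1ccc(cc1)S(=O)(=O)N=[N+]=[N-] (the acyl group of 16 comes from 2,2,2-trifluoroethyl trifluoroacetate, O=C(OCC(F)(F)F)C(F)(F)F, and is lost again)
Why: Detrifluoroacetylative (Regitz-type deacylative) diazo transfer; the kinetic enolate is trifluoroacetylated, the activated 1,3-diketone 16 accepts the diazo group from the sulfonyl azide and the trifluoroacetyl group is then cleaved, a protocol suited to enones that tolerate neither direct diazo transfer nor acylation of diazomethane.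

Step 10
Reactants: 14 (3S,5S)-5-(tert-butyldimethylsilyloxy)-3-(4,5-dimethoxynaphthalen-1-yl)-1-(triisopropylsilyloxy)hex-1-yne; 17 1-diazobut-3-en-2-one
Product: 22 2-[(1S,3S)-3-(tert-butyldimethylsilyloxy)-1-(4,5-dimethoxynaphthalen-1-yl)butyl]-3-(triisopropylsilyloxy)phenol, via vinylketene 18 (not isolated), via vinylcyclobutenone 19 (not isolated), via dienylketene 20 (not isolated), via cyclohexadienone 21 (not isolated)
Conditions: hν (350–365 nm, Pyrex), 17 (1.5 equiv, slow addition), ClCH2CH2Cl, rt; then 80 °C
Reagents that add atoms: none
Why: Danheiser benzannulation in its photochemical form; the closest known reaction type is the irradiation of α,β-unsaturated diazo ketones with 1-siloxyalkynes to give resorcinol monosilyl ethers. Light expels N2 from 17 and the vinyl group shifts to the carbene carbon (Wolff rearrangement, forming C6–C7) to give 18. The alkyne carbon of 14 remote from oxygen, the nucleophilic one, attacks the ketene carbonyl carbon, so the [2+2] adduct 19 has C4a–C8a and C5–C6 in place with the side chain on C4a. Ring strain drives conrotatory 4π opening to 20, and ring A closes by thermal disrotatory 6π electrocyclisation (C8–C8a) to 21, which tautomerises to 22; the final heating completes this sequence. No stereocentre is created: the sp3 centres of 19 and 21 vanish on aromatisation, and C2 and C4 are spectators under neutral, non-ionising conditions. The selectivity needed is regiochemical, and it is secured by the polarisation of the ynol ether against the ketene, which places the chain between the free hydroxyl and the silyl ether. Irradiation at 350–365 nm, where the diazo ketone still absorbs and the dimethoxynaphthalene hardly does, and slow feeding of 17 in excess keep the light on the right chromophore and the ketene concentration low.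

Step 11
Reactants: 22 2-[(1S,3S)-3-(tert-butyldimethylsilyloxy)-1-(4,5-dimethoxynaphthalen-1-yl)butyl]-3-(triisopropylsilyloxy)phenol
Product: 23 2-[(1S,3S)-1-(4,5-dimethoxynaphthalen-1-yl)-3-hydroxybutyl]benzene-1,3-diol
Conditions: Bu4NF (3 equiv), THF, 0 °C → rt, under Ar
Reagents that add atoms: none
Why: Fluoride-mediated cleavage of the aryl and the alkyl silyl ether in one operation; the conditions are non-acidic, so the doubly benzylic C4 is safe, and because the two ring A hydroxyls of 23 are equivalent no selectivity is required.

Step 12
Reactants: 23 2-[(1S,3S)-1-(4,5-dimethoxynaphthalen-1-yl)-3-hydroxybutyl]benzene-1,3-diol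
Product: 24 (2R,4S)-4-(4,5-dimethoxynaphthalen-1-yl)-2-methylchroman-5-ol (cladonaphchrom A)
Conditions: PPh3 (1.5 equiv), DIAD (1.5 equiv), THF (dilute), 0 °C → rt
Reagents that add atoms: none
Why: Intramolecular Mitsunobu etherification; the secondary alcohol is activated as an alkoxyphosphonium ion and displaced by a phenoxide oxygen in a 6-exo-tet SN2 closure with inversion, which turns the S carbinol into the R centre at C2 and gives the trans chroman, while the other phenol remains as the C5 hydroxyl.

## Compound list

1 | 1,8-dimethoxynaphthalene | COc1cccc2cccc(OC)c12 | starting material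
2 | 1-bromo-4,5-dimethoxynaphthalene | COc1cccc2c(Br)ccc(OC)c12 | intermediate
3 | tert-butyl 2-(4,5-dimethoxynaphthalen-1-yl)acetate | COc1cccc2c(CC(=O)OC(C)(C)C)ccc(OC)c12 | intermediate
4 | 2-(4,5-dimethoxynaphthalen-1-yl)acetic acid | COc1cccc2c(CC(=O)O)ccc(OC)c12 | intermediate
5 | (S)-2-methyloxirane ((S)-propylene oxide) | C[C@H]1CO1 | starting material
6 | (4S)-2-(4,5-dimethoxynaphthalen-1-yl)-4-hydroxypentanoic acid, mixture of C2 epimers | COc1cccc2c(C(C[C@H](C)O)C(=O)O)ccc(OC)c12 | intermediate
7 | (5S)-3-(4,5-dimethoxynaphthalen-1-yl)-5-methyloxolan-2-one, mixture of C3 epimers | COc1cccc2c(C3C[C@H](C)OC3=O)ccc(OC)c12 | intermediate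
8 | (3S,5S)-3-(4,5-dimethoxynaphthalen-1-yl)-5-methyloxolan-2-one (cis) | COc1cccc2c([C@@H]3C[C@H](C)OC3=O)ccc(OC)c12 | intermediate
9 | potassium (2S,4S)-2-(4,5-dimethoxynaphthalen-1-yl)-4-hydroxypentanoate | COc1cccc2c([C@@H](C(=O)[O-])C[C@H](C)O)ccc(OC)c12.[K+] | intermediate
10 | tert-butyldimethylsilyl (2S,4S)-4-(tert-butyldimethylsilyloxy)-2-(4,5-dimethoxynaphthalen-1-yl)pentanoate | COc1cccc2c([C@@H](C(=O)O[Si](C)(C)C(C)(C)C)C[C@H](C)O[Si](C)(C)C(C)(C)C)ccc(OC)c12 | intermediate
11 | (2S,4S)-4-(tert-butyldimethylsilyloxy)-2-(4,5-dimethoxynaphthalen-1-yl)pentanoic acid | COc1cccc2c([C@@H](C(=O)O)C[C@H](C)O[Si](C)(C)C(C)(C)C)ccc(OC)c12 | intermediate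
12 | methyl (2S,4S)-4-(tert-butyldimethylsilyloxy)-2-(4,5-dimethoxynaphthalen-1-yl)pentanoate | COc1cccc2c([C@@H](C(=O)OC)C[C@H](C)O[Si](C)(C)C(C)(C)C)ccc(OC)c12 | intermediate
13 | lithium (3S,5S)-5-(tert-butyldimethylsilyloxy)-3-(4,5-dimethoxynaphthalen-1-yl)hex-1-yn-1-olate | COc1cccc2c([C@@H](C#C[O-])C[C@H](C)O[Si](C)(C)C(C)(C)C)ccc(OC)c12.[Li+] | intermediate
14 | (3S,5S)-5-(tert-butyldimethylsilyloxy)-3-(4,5-dimethoxynaphthalen-1-yl)-1-(triisopropylsilyloxy)hex-1-yne | COc1cccc2c([C@@H](C#CO[Si](C(C)C)(C(C)C)C(C)C)C[C@H](C)O[Si](C)(C)C(C)(C)C)ccc(OC)c12 | intermediate
15 | but-3-en-2-one (methyl vinyl ketone) | CC(=O)C=C | starting material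
16 | 1,1,1-trifluorohex-5-ene-2,4-dione | C=CC(=O)CC(=O)C(F)(F)F | intermediate
17 | 1-diazobut-3-en-2-one | C=CC(=O)C=[N+]=[N-] | intermediate
18 | buta-1,3-dien-1-one (vinylketene) | C=CC=C=O | intermediate
19 | 2-[(1S,3S)-3-(tert-butyldimethylsilyloxy)-1-(4,5-dimethoxynaphthalen-1-yl)butyl]-4-ethenyl-3-(triisopropylsilyloxy)cyclobut-2-en-1-one, both epimers at the ring sp3 carbon | COc1cccc2c([C@@H](C3=C(O[Si](C(C)C)(C(C)C)C(C)C)C(C=C)C3=O)C[C@H](C)O[Si](C)(C)C(C)(C)C)ccc(OC)c12 | intermediate
20 | (3E)-2-[(1S,3S)-3-(tert-butyldimethylsilyloxy)-1-(4,5-dimethoxynaphthalen-1-yl)butyl]-3-(triisopropylsilyloxy)hexa-1,3,5-trien-1-one | COc1cccc2c([C@@H](C(=C=O)/C(O[Si](C(C)C)(C(C)C)C(C)C)=C\C=C)C[C@H](C)O[Si](C)(C)C(C)(C)C)ccc(OC)c12 | intermediate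
21 | 2-[(1S,3S)-3-(tert-butyldimethylsilyloxy)-1-(4,5-dimethoxynaphthalen-1-yl)butyl]-3-(triisopropylsilyloxy)cyclohexa-2,4-dien-1-one | COc1cccc2c([C@@H](C3=C(O[Si](C(C)C)(C(C)C)C(C)C)C=CCC3=O)C[C@H](C)O[Si](C)(C)C(C)(C)C)ccc(OC)c12 | intermediate
22 | 2-[(1S,3S)-3-(tert-butyldimethylsilyloxy)-1-(4,5-dimethoxynaphthalen-1-yl)butyl]-3-(triisopropylsilyloxy)phenol | COc1cccc2c([C@@H](c3c(O)cccc3O[Si](C(C)C)(C(C)C)C(C)C)C[C@H](C)O[Si](C)(C)C(C)(C)C)ccc(OC)c12 | intermediate
23 | 2-[(1S,3S)-1-(4,5-dimethoxynaphthalen-1-yl)-3-hydroxybutyl]benzene-1,3-diol | COc1cccc2c([C@@H](c3c(O)cccc3O)C[C@H](C)O)ccc(OC)c12 | intermediate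
24 | (2R,4S)-4-(4,5-dimethoxynaphthalen-1-yl)-2-methylchroman-5-ol (cladonaphchrom A) | COc1cccc2c([C@@H]3C[C@@H](C)Oc4cccc(O)c43)ccc(OC)c12 | target

## Step count and least certain steps

Total step count: 12. Longest linear sequence: 11 steps (1 → 2 → 3 → 4 → 7 → 8 → 11 → 12 → 14 → 22 → 23 → 24); step 9 is a one-step side branch that joins at step 10.

**Step 10 (key step).** The naphthalene of 14 may take the light or act as a triplet sensitiser and divert the excited diazo ketone from the Wolff pathway. The ketene may also be lost by dimerisation or by acylating the product phenol, and the [2+2] addition at the α-branched, hindered alkyne carbon may be slow, so that 14 is left unconverted. Fallback, from 14 back to 22: the vinylketene 18 is generated thermally, without light. 14 is heated in toluene at 80–110 °C with cyclobut-2-en-1-one F1, freshly liberated from commercial 3-bromocyclobutan-1-one with Bu3N. Electrocyclic opening of the four-membered ring gives 18, and the route continues through 19, 20 and 21 to 22.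

**Step 8.** The carbenoid base may remove the acidic α-aryl hydrogen of 12 instead of adding to the carbonyl. That would stall the conversion and scramble the future C4 by proton exchange between ester and enolate; excess n-BuLi may also metalate the dimethoxynaphthalene. Fallback, from 12 back to 14 through 13: the carbon is added by olefination and the oxygen by acetylide oxidation. 12 is reduced with i-Bu2AlH at −78 °C to the α-aryl aldehyde F2, which is used at once and never meets base. CBr4/PPh3 (Corey–Fuchs) gives the 1,1-dibromoalkene F3, and n-BuLi then gives the terminal alkyne F4. Deprotonation of F4 with LiN(SiMe3)2 and oxidation of the lithium acetylide with LiOO-t-Bu should give the ynolate 13, which i-Pr3SiOTf converts into 14.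

**Step 5.** The thermodynamic bias toward the cis lactone may be too small, which would mean poor diastereoselection and a laborious separate-and-recycle loop. Fallback, from 7 back to 8: the centre is set by substrate-controlled hydrogenation. The enolate of 7 (LiN(i-Pr)2) is selenenylated with PhSeBr to the α-selenide F5. Oxidation with H2O2 and syn-elimination give the butenolide F6, in which both epimers of 7 converge. Hydrogenation (H2, Pd/C, EtOAc) from the face opposite the C5 methyl group should deliver 8.

**Step 9.** 15 may polymerise anionically or add to its own enolate during enolisation, and the product may be lost by dipolar self-addition on concentration. Fallback, from 15 back to 17: the double bond is masked. Conjugate addition of PhSeH (from PhSeSePh and NaBH4) to 15 gives the selenide ketone F7. The same trifluoroacetylation leads to the diketone F8 and diazo transfer to the diazo selenide F9. Oxidation with NaIO4 and selenoxide elimination at or below room temperature then release 17.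

**Step 12.** The activated secondary alcohol may eliminate to an alkene, or the second free phenol may undergo intermolecular etherification instead of ring closure. Fallback, from 22 back to 24: the two ring A oxygens are kept differentiated. Camphorsulfonic acid in MeOH removes only the alkyl silyl ether of 22 to give the monosilylated phenol alcohol F10. PPh3/DIAD closes the ring with inversion to the silylated chroman F11, and Bu4NF then frees the C5 hydroxyl to give 24.

## Further compounds

F1 | step 10 | cyclobut-2-en-1-one | O=C1C=CC1
F2 | step 8 | (2S,4S)-4-(tert-butyldimethylsilyloxy)-2-(4,5-dimethoxynaphthalen-1-yl)pentanal | COc1cccc2c([C@@H](C=O)C[C@H](C)O[Si](C)(C)C(C)(C)C)ccc(OC)c12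
F3 | step 8 | (3R,5S)-1,1-dibromo-5-(tert-butyldimethylsilyloxy)-3-(4,5-dimethoxynaphthalen-1-yl)hex-1-ene | COc1cccc2c([C@@H](C=C(Br)Br)C[C@H](C)O[Si](C)(C)C(C)(C)C)ccc(OC)c12
F4 | step 8 | (3R,5S)-5-(tert-butyldimethylsilyloxy)-3-(4,5-dimethoxynaphthalen-1-yl)hex-1-yne | COc1cccc2c([C@@H](C#C)C[C@H](C)O[Si](C)(C)C(C)(C)C)ccc(OC)c12
F5 | step 5 | (5S)-3-(4,5-dimethoxynaphthalen-1-yl)-5-methyl-3-(phenylselanyl)oxolan-2-one, mixture of C3 epimers | COc1cccc2c(C3([Se]c4ccccc4)C[C@H](C)OC3=O)ccc(OC)c12
F6 | step 5 | (5S)-3-(4,5-dimethoxynaphthalen-1-yl)-5-methylfuran-2(5H)-one | COc1cccc2c(C3=C[C@H](C)OC3=O)ccc(OC)c12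
F7 | step 9 | 4-(phenylselanyl)butan-2-one | CC(=O)CC[Se]c1ccccc1
F8 | step 9 | 1,1,1-trifluoro-6-(phenylselanyl)hexane-2,4-dione | FC(F)(F)C(=O)CC(=O)CC[Se]c1ccccc1
F9 | step 9 | 1-diazo-4-(phenylselanyl)butan-2-one | [N-]=[N+]=CC(=O)CC[Se]c1ccccc1
F10 | step 12 | 2-[(1S,3S)-1-(4,5-dimethoxynaphthalen-1-yl)-3-hydroxybutyl]-3-(triisopropylsilyloxy)phenol | COc1cccc2c([C@@H](c3c(O)cccc3O[Si](C(C)C)(C(C)C)C(C)C)C[C@H](C)O)ccc(OC)c12
F11 | step 12 | (2R,4S)-4-(4,5-dimethoxynaphthalen-1-yl)-2-methyl-5-(triisopropylsilyloxy)chromane | COc1cccc2c([C@@H]3C[C@@H](C)Oc4cccc(O[Si](C(C)C)(C(C)C)C(C)C)c43)ccc(OC)c12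
A1 | alternative 1 | (4S)-5-(benzyloxy)-4-(4,5-dimethoxynaphthalen-1-yl)chroman-2-one | COc1cccc2c([C@@H]3CC(=O)Oc4cccc(OCc5ccccc5)c43)ccc(OC)c12
A2 | alternative 1 | (3S)-4-(benzyloxy)-3-(4,5-dimethoxynaphthalen-1-yl)indan-1-one | COc1cccc2c([C@@H]3CC(=O)c4cccc(OCc5ccccc5)c43)ccc(OC)c12
A3 | alternative 2 | (2R,4S)-2-ethoxy-4-(4,5-dimethoxynaphthalen-1-yl)chroman-5-ol (cis) | COc1cccc2c([C@@H]3C[C@H](OCC)Oc4cccc(O)c43)ccc(OC)c12
A4 | alternative 2 | 2-[(4,5-dimethoxynaphthalen-1-yl)(hydroxy)methyl]benzene-1,3-diol (racemic) | COc1cccc2c(C(O)c3c(O)cccc3O)ccc(OC)c12
A5 | alternative 2 | 6-[(4,5-dimethoxynaphthalen-1-yl)methylidene]-5-hydroxycyclohexa-2,4-dien-1-one | COc1cccc2c(C=C3C(=O)C=CC=C3O)ccc(OC)c12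
A6 | alternative 2 | ethoxyethene (ethyl vinyl ether) | C=COCC
A7 | alternative 3 | (4S)-4-(4,5-dimethoxynaphthalen-1-yl)chromane-2,5-diol, both anomers | COc1cccc2c([C@@H]3CC(O)Oc4cccc(O)c43)ccc(OC)c12
A8 | alternative 3 | 2-[1-(4,5-dimethoxynaphthalen-1-yl)ethenyl]benzene-1,3-diol | COc1cccc2c(C(=C)c3c(O)cccc3O)ccc(OC)c12
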